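**Plan**

- Ring A is the 2,4-dihydroxy-5-prenylphenyl ring and ring B the 3-hydroxy-2-prenylphenyl ring (prenyl = 3-methylbut-2-en-1-yl). The retrosynthesis cuts the three O–CH2OMe bonds, takes C=O back to CH–OH, cuts the bond between C1 of ring A and the carbonyl carbon, and cuts the two aryl–CH2 bonds of the prenyl groups (A: C5–CH2; B: C2–CH2).
- Enabling feature: in ring A, C1 (acyl) and C5 (prenyl) are each ortho to one oxygen and para to the other. These are the two equivalent C–Br carbons of C2v-symmetric 4,6-dibromoresorcinol, and the O2 acetal next to C1 can chelate lithium. The carbonyl carbon sits on ring B as a non-enolisable aldehyde next to the prenylated C2.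
- Forward, ring A: 1 → bis-MOM ether 2 → first Br→Li→Cu exchange and prenyl bromide → bromide 5. Ring B: 6 → MOM ether 7 → Stille prenylation → aldehyde 8.
- Union: second Br→Li exchange on 5 and addition to 8 gives carbinol 11, Dess–Martin oxidation gives ketone 12, and acid methanolysis of the three MOM ethers gives 13.
- Stereochemistry: the target has no stereocentre, no axis and no E/Z-stereogenic alkene (each alkene carries two methyls), so it is a single achiral compound and nothing has to be set. The carbinol centre of 11 forms as a racemate and is removed in step 6.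

Key step: step 5

**Step 1**
Reactants: 1 4,6-dibromobenzene-1,3-diol
Product: 2 1,5-dibromo-2,4-bis(methoxymethoxy)benzene
Conditions: MOMCl (2.5 equiv), i-Pr2NEt (3 equiv), CH2Cl2, 0 °C → rt
Reagents that add atoms: chloromethyl methyl ether (MOMCl), COCCl
Why: Williamson-type O-alkylation of both acidic ortho-bromophenols with the reactive α-chloro ether should give the bis-acetal, which keeps the two C–Br bonds equivalent and supplies the oxygen that later chelates lithium.

**Step 2**
Reactants: 2 1,5-dibromo-2,4-bis(methoxymethoxy)benzene
Product: 5 1-bromo-2,4-bis(methoxymethoxy)-5-(3-methylbut-2-en-1-yl)benzene, via aryllithium 3 (not isolated), via arylcopper 4 (not isolated)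
Conditions: n-BuLi (1.0 equiv), THF, −78 °C; CuBr·SMe2 (1.0 equiv), −78 → −40 °C; prenyl bromide, −78 °C → rt
Reagents that add atoms: 1-bromo-3-methylbut-2-ene (prenyl bromide), CC(C)=CCBr
Why: The two C–Br bonds are equivalent and the first bromine–lithium exchange makes the ring too electron-rich for a second, so one equivalent of n-BuLi should give the mono-aryllithium, which after transmetalation to copper undergoes allylic substitution at the unhindered CH2 terminus of prenyl bromide (organocopper allylation) to give the linear prenyl arene.

**Step 3**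
Reactants: 6 2-bromo-3-hydroxybenzaldehyde
Product: 7 2-bromo-3-(methoxymethoxy)benzaldehyde
Conditions: MOMCl (1.3 equiv), i-Pr2NEt (1.5 equiv), CH2Cl2, 0 °C → rt
Reagents that add atoms: chloromethyl methyl ether (MOMCl), COCCl
Why: Williamson-type O-alkylation of the phenol under amine base leaves the aldehyde untouched and removes the acidic proton that would quench the aryllithium of step 5.

**Step 4**
Reactants: 7 2-bromo-3-(methoxymethoxy)benzaldehyde
Product: 8 3-(methoxymethoxy)-2-(3-methylbut-2-en-1-yl)benzaldehyde
Conditions: tributyl(prenyl)stannane (1.3 equiv), Pd(PPh3)4 (5 mol %), DMF, 90 °C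
Reagents that add atoms: tributyl(3-methylbut-2-en-1-yl)stannane, CCCC[Sn](CCCC)(CCCC)CC=C(C)C
Why: Stille coupling by oxidative addition of Pd(0) into the C–Br bond activated by the ortho formyl group, tin-to-palladium transfer of the prenyl group and reductive elimination at the less substituted CH2 terminus of the prenyl–palladium should give the linear 2-prenyl aldehyde under neutral conditions that spare the aldehyde and the acetal.

**Step 5**
Reactants: 5 1-bromo-2,4-bis(methoxymethoxy)-5-(3-methylbut-2-en-1-yl)benzene; 8 3-(methoxymethoxy)-2-(3-methylbut-2-en-1-yl)benzaldehyde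
Product: 11 rac-[2,4-bis(methoxymethoxy)-5-(3-methylbut-2-en-1-yl)phenyl][3-(methoxymethoxy)-2-(3-methylbut-2-en-1-yl)phenyl]methanol, via aryllithium 9 (not isolated), via lithium alkoxide 10 (not isolated)
Conditions: n-BuLi (1.05 equiv), THF, −78 °C; then 8 in THF, −78 → −30 °C; H2O
Reagents that add atoms: none
Why: Bromine–lithium exchange at C1 of ring A (ortho to O2, para to O4) gives an aryllithium held by chelation to the O2 methoxymethyl ether, and this carbanion adds to the non-enolisable aldehyde carbon of 8 to give the lithium diarylmethoxide, which is protonated on work-up. The closest known reaction type is the 1,2-addition of ortho-alkoxyaryllithium reagents to aryl aldehydes, here used as a union of two carbons that are both electrophilic in their precursors (C–Br and C=O) through polarity reversal at the ring carbon. No ring is closed. The one new stereocentre, the carbinol carbon, forms without control as a racemate and is deleted in step 6, so it has no bearing on the achiral target. The step needs site fidelity and chemoselectivity: exchange must outrun deprotonation at C3–H between the two acetal oxygens, and carbonyl addition must outrun deprotonation of the benzylic–allylic CH2 of 8, and both should hold at −78 °C where exchange and addition are faster than proton transfer. A polar two-electron union is chosen because an acyl radical at this carbon would cyclise 5-exo onto the ortho prenyl alkene of ring B and acid-mediated acylation would attack the prenyl groups.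

**Step 6**
Reactants: 11 rac-[2,4-bis(methoxymethoxy)-5-(3-methylbut-2-en-1-yl)phenyl][3-(methoxymethoxy)-2-(3-methylbut-2-en-1-yl)phenyl]methanol
Product: 12 [2,4-bis(methoxymethoxy)-5-(3-methylbut-2-en-1-yl)phenyl][3-(methoxymethoxy)-2-(3-methylbut-2-en-1-yl)phenyl]methanone
Conditions: DMP (1.3 equiv), pyridine, CH2Cl2, 0 °C → rt
Reagents that add atoms: none
Why: Dess–Martin oxidation of the doubly benzylic secondary alcohol by ligand exchange at iodine(V) and α-C–H elimination under pyridine-buffered conditions should spare the acetals and both trisubstituted alkenes and removes the only stereocentre of the route.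

**Step 7**
Reactants: 12 [2,4-bis(methoxymethoxy)-5-(3-methylbut-2-en-1-yl)phenyl][3-(methoxymethoxy)-2-(3-methylbut-2-en-1-yl)phenyl]methanone
Product: 13 cudraphenone B, [2,4-dihydroxy-5-(3-methylbut-2-en-1-yl)phenyl][3-hydroxy-2-(3-methylbut-2-en-1-yl)phenyl]methanone
Conditions: 3 M aq HCl, MeOH, 40 °C
Reagents that add atoms: none
Why: Acid-catalysed transacetalisation (methanolysis) of the three aryl MOM ethers should outpace protonation of the trisubstituted alkenes in dilute methanolic HCl, a selectivity with close precedent for MOM-protected ortho-prenylphenols, and the O2 ether is further activated by the neighbouring carbonyl.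

**Compound list**

1 | 4,6-dibromobenzene-1,3-diol (4,6-dibromoresorcinol) | Oc1cc(O)c(Br)cc1Br | starting material
2 | 1,5-dibromo-2,4-bis(methoxymethoxy)benzene | COCOc1cc(OCOC)c(Br)cc1Br | intermediate
3 | [5-bromo-2,4-bis(methoxymethoxy)phenyl]lithium | [Li]c1cc(Br)c(OCOC)cc1OCOC | intermediate
4 | [5-bromo-2,4-bis(methoxymethoxy)phenyl]copper(I) | [Cu]c1cc(Br)c(OCOC)cc1OCOC | intermediate
5 | 1-bromo-2,4-bis(methoxymethoxy)-5-(3-methylbut-2-en-1-yl)benzene | COCOc1cc(OCOC)c(CC=C(C)C)cc1Br | intermediate
6 | 2-bromo-3-hydroxybenzaldehyde | O=Cc1cccc(O)c1Br | starting material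
7 | 2-bromo-3-(methoxymethoxy)benzaldehyde | COCOc1cccc(C=O)c1Br | intermediate
8 | 3-(methoxymethoxy)-2-(3-methylbut-2-en-1-yl)benzaldehyde | COCOc1cccc(C=O)c1CC=C(C)C | intermediate
9 | [2,4-bis(methoxymethoxy)-5-(3-methylbut-2-en-1-yl)phenyl]lithium | [Li]c1cc(CC=C(C)C)c(OCOC)cc1OCOC | intermediate
10 | lithium [2,4-bis(methoxymethoxy)-5-(3-methylbut-2-en-1-yl)phenyl][3-(methoxymethoxy)-2-(3-methylbut-2-en-1-yl)phenyl]methanolate (racemate) | [Li+].[O-]C(c1cc(CC=C(C)C)c(OCOC)cc1OCOC)c1cccc(OCOC)c1CC=C(C)C | intermediate
11 | rac-[2,4-bis(methoxymethoxy)-5-(3-methylbut-2-en-1-yl)phenyl][3-(methoxymethoxy)-2-(3-methylbut-2-en-1-yl)phenyl]methanol | COCOc1cc(OCOC)c(CC=C(C)C)cc1C(O)c1cccc(OCOC)c1CC=C(C)C | intermediate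
12 | [2,4-bis(methoxymethoxy)-5-(3-methylbut-2-en-1-yl)phenyl][3-(methoxymethoxy)-2-(3-methylbut-2-en-1-yl)phenyl]methanone | COCOc1cc(OCOC)c(CC=C(C)C)cc1C(=O)c1cccc(OCOC)c1CC=C(C)C | intermediate
13 | cudraphenone B, [2,4-dihydroxy-5-(3-methylbut-2-en-1-yl)phenyl][3-hydroxy-2-(3-methylbut-2-en-1-yl)phenyl]methanone (achiral) | CC(C)=CCc1cc(C(=O)c2cccc(O)c2CC=C(C)C)c(O)cc1O | target

**Step count**

Total steps: 7. Longest linear sequence: 5 steps (1 → 2 → 5 → 11 → 12 → 13, and equally 6 → 7 → 8 → 11 → 12 → 13).

**Steps most likely to fail, with fallbacks**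

Step 7. Once a phenol next to a prenyl group is unmasked in acid, protonation of the alkene and ring closure to a 2,2-dimethylchroman, or addition of methanol across the alkene, may compete with acetal cleavage. The fallback sets out from ketone 12 and exchanges the acetals for silyl groups with TMSOTf and 2,2′-bipyridyl in CH2Cl2 at 0 °C. This should give [2,4-bis(trimethylsilyloxy)-5-(3-methylbut-2-en-1-yl)phenyl][3-(trimethylsilyloxy)-2-(3-methylbut-2-en-1-yl)phenyl]methanone F1, so that no free phenol stands beside the electrophile. Brief treatment with water at room temperature should then cleave the O–Si bonds and return to the route at target 13.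

Step 4. Reductive elimination from the η3-prenyl palladium may deliver the reverse-prenyl (1,1-dimethylallyl) isomer, and the bromide flanked by two ortho substituents may couple slowly so that protodebromination takes over. The fallback sets out from bromide 7 and uses a Stille coupling with allyltributylstannane (Pd(PPh3)4, toluene, 100 °C), where no regiochemical choice exists, to give 2-allyl-3-(methoxymethoxy)benzaldehyde F2. Olefin cross-metathesis of the terminal alkene with excess 2-methylbut-2-ene ((H2IMes)(PCy3)Cl2Ru=CHPh, CH2Cl2, 40 °C) should then build the trisubstituted alkene and return to the route at aldehyde 8.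

Step 5. Proton transfer may outrun carbonyl addition, either from the benzylic–allylic CH2 of 8 to the aryllithium or by migration of the anion to C3 between the two acetal oxygens of ring A, leaving reduced arene and unreacted aldehyde. The fallback sets out from bromide 5 and uses a Miyaura borylation (B2pin2, KOAc, PdCl2(dppf), dioxane, 85 °C) to give 2-[2,4-bis(methoxymethoxy)-5-(3-methylbut-2-en-1-yl)phenyl]-4,4,5,5-tetramethyl-1,3,2-dioxaborolane F3. Rhodium(I)-catalysed 1,2-addition of this boronate to aldehyde 8 ([Rh(cod)OH]2, dioxane/H2O, 60 °C) proceeds through a non-basic aryl–rhodium species and should return to the route at carbinol 11.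

**Further compounds**

F1 | step 7 | [2,4-bis(trimethylsilyloxy)-5-(3-methylbut-2-en-1-yl)phenyl][3-(trimethylsilyloxy)-2-(3-methylbut-2-en-1-yl)phenyl]methanone | CC(C)=CCc1cc(C(=O)c2cccc(O[Si](C)(C)C)c2CC=C(C)C)c(O[Si](C)(C)C)cc1O[Si](C)(C)C
F2 | step 4 | 2-allyl-3-(methoxymethoxy)benzaldehyde | COCOc1cccc(C=O)c1CC=C
F3 | step 5 | 2-[2,4-bis(methoxymethoxy)-5-(3-methylbut-2-en-1-yl)phenyl]-4,4,5,5-tetramethyl-1,3,2-dioxaborolane | COCOc1cc(OCOC)c(CC=C(C)C)cc1B1OC(C)(C)C(C)(C)O1
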